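## Structural features

The target is a compact tetracycle built around two adjacent aminal carbons. Ring A is a 2,3-dibromopyrrole whose nitrogen N1 and carbon C5 are bridged by the six-membered lactam ring B (N1, C5, C15(=O), N14, C10, C6). The pyrrolidine ring C (N14, C10, C11–C13) shares the N14–C10 bond with ring B, and the cyclic N-methylguanidine ring D (C6, N7(Me), C8, N9, C10) shares the C6–C10 bond with it. C10 is fully substituted and carries N9, N14, C6 and C11; its neighbour C6 is an aminal CH between the pyrrole nitrogen N1 and N7, and rings B and D are cis-fused, which corresponds to (6S,10R). The fragile elements are the two aminal centres (C6 can ionise or ring-open and re-close through pyrrole carbon C4 to the isophakellin skeleton), the basic and oxidisable free guanidine, the electron-rich pyrrole, and the two aryl C–Br bonds, which rule out late hydrogenolysis. The real difficulty is the absolute configuration of the quaternary C10; once it is fixed, C6 follows, because a five-membered ring D can only be cis-fused to ring B. The key step exploits the fact that, with C6 at the oxidation level of an N-acylpyrrole carbonyl, C10 is the acidic α-carbon of a glycine unit locked in ring B and already bonded to N9 and N14, so ring C is only a three-carbon bridge from the C10 enolate to N14.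

## Logic of the disconnections

21 to 20. The carbamate C–N bond on the exocyclic guanidine nitrogen is cut first. A guanidine that stays acylated to the end is neither strongly basic nor easily oxidised, and this carbamate leaves under acid that does not touch aryl bromides. The forward step must not ionise the C6 or C10 aminal.

20 to 19. The C2–Br and C3–Br bonds are cut. A bromine at C2 would sit beside the C6 carbonyl of every N-acylpyrrole intermediate, twist it out of conjugation and make it a stronger acylating agent, so halogenation is placed after C6 has reached the aminal level. The forward step needs substitution at the two pyrrole positions remote from C15 and an inert guanidine.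

19 to 17 (through 18). C6–N7 is cut, which opens ring D and removes the C6 stereocentre, leaving a C6 hemiaminal and an open N-methylguanidine on N9. The forward step must turn the hydroxyl into a leaving group and close through N7 and not through the carbamate-bearing nitrogen; the C6 configuration is then dictated by C10.

17 to 12 and 15 (through 16). N9–C8 is cut, so that C8, N7 with its methyl group and the protected exocyclic nitrogen arrive in one reagent. The simplification is a primary amine; the demand is that the hindered, electron-poor N9 add to a strongly electrophilic carbon, which is why 15 is activated to 16. Compound 15 is cut at its N–C(S) bond into 13 and 14.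

12 to 11 to 10. The C=N bond of the N9 ketimine is restored, then the C6–H bond is removed to return C6 to the carbonyl level. The forward order is reduction before unmasking of N9, so that no N–H nucleophile ever sits five atoms from an acylating carbonyl and the hydrolysable N-acylpyrrole is gone before aqueous acid and amine bases are used. The hydride must stop at the carbinol and spare the ketimine and C15.

10 to 7 and 8 (through 9). C10–C11 and C13–N14 are cut; ring C and the only stereocentre disappear, and a flat, racemic, enolisable bicycle remains. The stereochemical problem is reduced to an enantiofacial alkylation of one planar enolate. The forward step needs carbon alkylation before nitrogen alkylation, bromide before chloride, and face selection by a chiral cation.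

7 to 4 and 5 (through 6). C10–N9 is cut. N9 is brought in as a nucleophile on an electrophilic C10, and the ketimine then serves as protecting group, acidifying group and face-differentiating group for the key step. The forward step must functionalise C10–H without halogenating the pyrrole.

4 to 3, then 3 to 1 and 2. The two acyl–nitrogen bonds N1–C6 and N14–C15 are cut, which leads to commercial materials. The N-acylation of the pyrrole by an ester is uphill unless the product is deprotonated, so the forward step needs a stoichiometric base.

## Other disconnections considered

Alternative 1: The cut runs through C6–C10 and N14–C15 at once and turns the ring-free amide A4 into three components: the cyclic ketimine ester A1, the dibromopyrrole acid A2 and methyl isocyanide A3. In the forward Joullié–Ugi reaction, protonated A1 is attacked at C10 by the isocyanide carbon, the nitrilium ion is captured by the carboxylate of A2, and a Mumm acyl shift to N14 gives A4.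
- In its favour: one step makes the quaternary carbon and the C15 amide and brings in the N7 methyl group, both bromines and every carbon except C8. There is no N-acylpyrrole and no late bromination, and the ester of A4 is a latent N9 (Curtius rearrangement with retention).
- Against it here: C10 is formed with no control element. The components are achiral, and enantioselective Ugi reactions of ketimines are not an established tool, so a resolution or an unproven catalyst would be needed. A1 is a labile α-imino ester (enamine tautomer, oligomers), and ketimines are the less reactive Ugi partners. A3 is volatile and hazardous. After the key step the ester must become N9, C8 must be inserted, the C6 secondary amide must be taken down to the aminal level beside the C15 amide, and rings B and D must both be closed.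
- Comparison: Alternative 1 is the better plan on convergence and on carrying bromine and the N-methyl group from the start. The two key steps are equal in skeletal bonds formed (two each). The chosen step also closes ring C and sets C10 absolutely, and it needs only one hydride reduction at C6 against a partial reduction of a secondary amide.

Alternative 2: The cut removes N14 from between C15 and C10, so that A6 goes back to A5, in which ring B is contracted to a five-membered pyrrolyl ketone and ring C is opened to a 3-azidopropyl chain on C10. In the forward intramolecular Schmidt reaction, an acid promoter lets the azide add to the C15 ketone, and C10 migrates from C15 to nitrogen with retention while the two terminal azide nitrogens are extruded.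
- In its favour: two C–N bonds, ring C and the expansion of ring B come from one step, both stereocentres are relayed unchanged, and the three-carbon tether on the α-carbon is the ideal length for this reaction.
- Against it here: the ketone is a 2-acylpyrrole, a vinylogous amide of low electrophilicity. The migrating carbon is a quaternary aminal carbon next to an acylguanidine that is protonated under the conditions, so its migratory aptitude is doubtful and migration of pyrrole carbon C5 or fragmentation can compete. Strong acid meets two aminals. A5 already contains ring D, both stereocentres and a strained pyrrolizinone, so the asymmetric construction of C10 is only postponed. The Cbz group must be removed by hydrogenolysis before the bromines are introduced.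
- Comparison: Alternative 2 is the better plan in rings handled per step (one closed, one expanded) and equal to the chosen plan in needing a late dibromination. It is weaker in precursor simplicity and in the chemoselectivity risk of its key step, and its overall count is likely to be higher.

Alternative 3: The cut is C6–N7, so that A8 goes back to A7, in which C6 is a plain methylene and the N-methylguanidine hangs from N9. In the forward Hofmann–Löffler–Freytag-type relay, a hypervalent iodine oxidant and iodine under light iodinate N7, homolysis gives the guanidinyl radical, a 1,5-hydrogen shift moves the radical to C6 (α to N1), and oxidative capture by N7 closes ring D.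
- In its favour: ring D is closed by C–H amination at the last stage with no oxidation-state handle on C6. The bromines are present from the start, and C6 is again fixed by the cis fusion. A8 is the same compound as 20, so both plans end with the same deprotection.
- Against it here: nitrogen radicals from guanidines are far less developed than those from sulfonamides or carbamates, and several nitrogens can be iodinated. The N7 radical has an equally placed hydrogen at C11, and electrophilic iodine can attack C4 of the pyrrole. Most seriously, A7 has no carbonyl at C6, so C10 is not enolisable and the quaternary aminal centre must be made by some other asymmetric method.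
- Comparison: Alternative 3 is the better plan in end-game economy (no carbonyl reduction, no activation of C6, no bromination step) and equal in the way C6 is controlled. It is weaker in the construction of C10 and in the selectivity of the radical step.

Key step: step 4

Remarks on the chemistry (assumptions):
- Phakellin locants (N1, C6, N7, C10, N14, C15) are used for positions throughout; glycine methyl ester is used as its commercial hydrochloride 2.
- The precursor 7 is named as the 2,3-dihydro dione because C10 is an sp3 CH; its structure and that of 10 agree with the (6S,10R) target.
- The catalyst enantiomer is assumed to be the one that delivers the (R) centre at C10 of 10; a trial shows which of the two this is.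
- Compounds 11, 12, 17 and 18 are carried as mixtures of C6 epimers (no descriptor at C6 in their SMILES), because step 9 converges both epimers.

## Route

Step 1
Reactants: 1 2-(trichloroacetyl)pyrrole; 2 glycine methyl ester hydrochloride
Product: 3 methyl N-(1H-pyrrole-2-carbonyl)glycinate
Conditions: Et3N, MeCN, rt
Reagents that add atoms: none
Why: Haloform-type acyl substitution: the liberated amine attacks the trichloromethyl ketone and the trichloromethyl group leaves as chloroform, forming N14–C15 without protection of the pyrrole N–H.

Step 2
Reactants: 3 methyl N-(1H-pyrrole-2-carbonyl)glycinate
Product: 4 2,3-dihydropyrrolo[1,2-a]pyrazine-1,4-dione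
Conditions: NaH (1.2 equiv), THF, 0 °C to rt; then AcOH, 0 °C
Reagents that add atoms: none
Why: Base-mediated lactamisation (intramolecular N-acylation, 6-exo-trig): the pyrrolide attacks the methyl ester to form N1–C6. The released methoxide deprotonates the more acidic product, which pulls the otherwise reversible acyl transfer forward until the cold acid quench.

Step 3
Reactants: 4 2,3-dihydropyrrolo[1,2-a]pyrazine-1,4-dione; 5 benzophenone imine
Product: 7 racemic 3-[(diphenylmethylidene)amino]-2,3-dihydropyrrolo[1,2-a]pyrazine-1,4-dione, via C10 bromide 6 (not isolated)
Conditions: NBS (1.0 equiv), AIBN (cat.), PhCl, 80 °C; then 5, iPr2NEt, CH2Cl2, −20 °C to rt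
Reagents that add atoms: none
Why: Wohl–Ziegler bromination at the captodative C10–H (between N14 and the C6 carbonyl), as used for glycine templates; the doubly acylated pyrrole is deactivated toward electrophilic bromine. The labile N–H α-bromo lactam is displaced at once by the imine nitrogen, directly or through the cyclic N-acylimine, to give the Schiff base of the aminoglycine unit.

Step 4
Reactants: 7 racemic 3-[(diphenylmethylidene)amino]-2,3-dihydropyrrolo[1,2-a]pyrazine-1,4-dione; 8 1-bromo-3-chloropropane
Product: 10 (10aR)-10a-[(diphenylmethylidene)amino]-2,3-dihydro-1H-dipyrrolo[1,2-a:1',2'-d]pyrazine-5,10(10aH)-dione, via chloropropyl lactam 9 (not isolated)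
Conditions: the appropriate enantiomer of 2,6-bis(3,4,5-trifluorophenyl)-3,3',5,5'-tetrahydro-4,4'-spirobi[dinaphtho[2,1-c:1',2'-e]azepin]-4-ium bromide (2 mol %; binaphthyl axes of like configuration), Cs2CO3 (solid, 3 equiv), toluene, 0 °C; then Bu4NI (cat.), 45 °C
Reagents that add atoms: none
Why: Solid Cs2CO3 removes the C10–H of racemic 7, which is acidified by the N-acylpyrrole carbonyl C6 and the ketimine N9, and the planar, ring-locked 2-azaallyl enolate enters toluene as an ion pair with the C2-symmetric spiro ammonium cation; both enantiomers of 7 give the same enolate, so the step is stereoconvergent. The closest known reaction type is the asymmetric phase-transfer alkylation of α-substituted amino acid Schiff bases to quaternary α-amino acid derivatives, here with an amide nitrogen as the second α-substituent. SN2 attack of the enolate carbon on the bromide end of 8 forms C10–C11 and gives 9; the new stereocentre C10 is set by the catalyst, whose aryl-flanked binaphthyl walls cover one face of the enolate while the diphenylketimine, the only group that projects from the flat bicycle, fixes how the anion docks. In 9 the lactam N14–H is the only acidic site left, and its anion displaces chloride in a 5-exo-tet closure (C13–N14) that completes ring C, helped by warming and by iodide added only after the stereocentre is set. The step needs carbon before nitrogen alkylation, which the far greater acidity of C10–H over N14–H secures, carbon over oxygen alkylation, which the soft azaallyl carbon and the non-polar medium favour, and bromide before chloride, which leaving-group ability secures. Water-free solid–liquid conditions protect the N-acylpyrrole from hydrolysis, and the quaternary centre cannot racemise once formed.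

Step 5
Reactants: 10 (10aR)-10a-[(diphenylmethylidene)amino]-2,3-dihydro-1H-dipyrrolo[1,2-a:1',2'-d]pyrazine-5,10(10aH)-dione
Product: 11 (10aR)-10a-[(diphenylmethylidene)amino]-10-hydroxy-2,3,10,10a-tetrahydro-1H-dipyrrolo[1,2-a:1',2'-d]pyrazin-5-one (both C6 epimers)
Conditions: NaBH4 (1.0 equiv), THF–EtOH, −20 °C; aq. NH4Cl
Reagents that add atoms: none
Why: Chemoselective hydride addition to the ketone-like N-acylpyrrole carbonyl gives a tetrahedral pyrrole carbinol that is stable because the pyrrolide is a poor leaving group. The tertiary lactam C15 and the hindered diaryl ketimine on a tertiary carbon should not react at this temperature, and the C6 configuration is of no consequence.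

Step 6
Reactants: 11 (10aR)-10a-[(diphenylmethylidene)amino]-10-hydroxy-2,3,10,10a-tetrahydro-1H-dipyrrolo[1,2-a:1',2'-d]pyrazin-5-one
Product: 12 (10aR)-10a-amino-10-hydroxy-2,3,10,10a-tetrahydro-1H-dipyrrolo[1,2-a:1',2'-d]pyrazin-5-one hydrochloride
Conditions: 0.5 M aq. HCl, THF, 0 °C; Et2O wash, freeze-drying
Reagents that add atoms: hydrogen chloride, Cl
Why: Acid hydrolysis of the Schiff base frees N9 as its ammonium salt, and benzophenone is washed out. The quaternary C10 cannot epimerise, and the hemiaminal should tolerate cold dilute acid because the acylating N-acylpyrrole has already been removed.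

Step 7
Reactants: 13 tert-butyl carbamate; 14 methyl isothiocyanate
Product: 15 tert-butyl N-(methylcarbamothioyl)carbamate (N-Boc-N'-methylthiourea)
Conditions: NaH, THF, 0 °C to rt; then AcOH
Reagents that add atoms: none
Why: Addition of the carbamate anion to the isothiocyanate carbon gives the mono-Boc thiourea with the methyl group unambiguously on the other nitrogen.

Step 8
Reactants: 12 (10aR)-10a-amino-10-hydroxy-2,3,10,10a-tetrahydro-1H-dipyrrolo[1,2-a:1',2'-d]pyrazin-5-one hydrochloride; 15 tert-butyl N-(methylcarbamothioyl)carbamate
Product: 17 tert-butyl N-[{[(10aR)-10-hydroxy-5-oxo-2,3,10,10a-tetrahydro-1H-dipyrrolo[1,2-a:1',2'-d]pyrazin-10a-yl]amino}(methylamino)methylidene]carbamate, via N-Boc-N'-methylcarbodiimide 16 (not isolated)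
Conditions: 15, EDCI·HCl, Et3N, DMF, 0 °C; then 12, rt
Reagents that add atoms: none
Why: Desulfurative guanylation: EDCI converts the acylthiourea into the strongly electrophilic acyl carbodiimide 16, and the primary amine N9 adds to it to form N9–C8. The hydroxyl is a much poorer nucleophile than the amine, and no N-acylpyrrole is left to be attacked by the new guanidine N–H.

Step 9
Reactants: 17 tert-butyl N-[{[(10aR)-10-hydroxy-5-oxo-2,3,10,10a-tetrahydro-1H-dipyrrolo[1,2-a:1',2'-d]pyrazin-10a-yl]amino}(methylamino)methylidene]carbamate
Product: 19 N-Boc-7-N-methylphakellin (cis-fused tetracycle with the Boc group on the exocyclic guanidine nitrogen), via C6 mesylate 18 (not isolated)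
Conditions: MsCl, Et3N, CH2Cl2, −20 °C to rt
Reagents that add atoms: none
Why: Intramolecular amidoalkylation (hemiaminal to aminal exchange): mesylation makes the C6 hydroxyl a leaving group that departs with help from the pyrrole nitrogen or after chloride exchange, and the tethered N7–H closes ring D in a 5-exo mode under basic, kinetic conditions that favour nitrogen over pyrrole carbon. N7 hangs from N9 on C10 and can reach only the face of C6 syn to N9, so the cis fusion and the C6 configuration follow from C10 for either C6 epimer. The alkyl-substituted N7 is a far better nucleophile than the carbamate-bearing nitrogen.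

Step 10
Reactants: 19 N-Boc-7-N-methylphakellin
Product: 20 N-Boc-7-N-methyldibromophakellin
Conditions: NBS (2.05 equiv), THF, −20 to 0 °C, dark
Reagents that add atoms: N-bromosuccinimide, O=C1CCC(=O)N1Br
Why: Electrophilic aromatic bromination of an N-alkylpyrrole-2-carboxamide occurs at the two positions remote from the acyl group (C3, then C2) and spares C4 next to the carbonyl. The acylated guanidine is not basic or nucleophilic enough to interfere.

Step 11
Reactants: 20 N-Boc-7-N-methyldibromophakellin
Product: 21 (−)-7-N-methyldibromophakellin
Conditions: TFA, CH2Cl2, 0 °C to rt; then aq. NaHCO3
Reagents that add atoms: none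
Why: Acidolysis of the tert-butyl carbamate with loss of isobutene and carbon dioxide frees the guanidine. The aryl bromides, the lactam and the protonated aminal framework are stable to TFA, and neither stereocentre is touched.

## Compound list

1 | 2-(trichloroacetyl)pyrrole (2,2,2-trichloro-1-(1H-pyrrol-2-yl)ethanone) | O=C(c1ccc[nH]1)C(Cl)(Cl)Cl | starting material
2 | glycine methyl ester hydrochloride | COC(=O)CN.Cl | starting material
3 | methyl N-(1H-pyrrole-2-carbonyl)glycinate | COC(=O)CNC(=O)c1ccc[nH]1 | intermediate
4 | 2,3-dihydropyrrolo[1,2-a]pyrazine-1,4-dione (rings A and B, C10 methylene) | O=C1NCC(=O)n2cccc12 | intermediate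
5 | benzophenone imine (diphenylmethanimine) | N=C(c1ccccc1)c1ccccc1 | starting material
6 | racemic 3-bromo-2,3-dihydropyrrolo[1,2-a]pyrazine-1,4-dione | O=C1NC(Br)C(=O)n2cccc12 | intermediate (not isolated)
7 | racemic 3-[(diphenylmethylidene)amino]-2,3-dihydropyrrolo[1,2-a]pyrazine-1,4-dione | O=C1NC(N=C(c2ccccc2)c2ccccc2)C(=O)n2cccc12 | intermediate
8 | 1-bromo-3-chloropropane | ClCCCBr | starting material
9 | (3S)-3-(3-chloropropyl)-3-[(diphenylmethylidene)amino]-2,3-dihydropyrrolo[1,2-a]pyrazine-1,4-dione | O=C1N[C@@](CCCCl)(N=C(c2ccccc2)c2ccccc2)C(=O)n2cccc12 | intermediate (not isolated)
10 | (10aR)-10a-[(diphenylmethylidene)amino]-2,3-dihydro-1H-dipyrrolo[1,2-a:1',2'-d]pyrazine-5,10(10aH)-dione (rings A, B, C; C10 of the target is R) | O=C1N2CCC[C@]2(N=C(c3ccccc3)c3ccccc3)C(=O)n3cccc13 | intermediate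
11 | (10aR)-10a-[(diphenylmethylidene)amino]-10-hydroxy-2,3,10,10a-tetrahydro-1H-dipyrrolo[1,2-a:1',2'-d]pyrazin-5-one, both epimers at the carbinol carbon (C6 of the target) | O=C1N2CCC[C@]2(N=C(c3ccccc3)c3ccccc3)C(O)n3cccc13 | intermediate
12 | (10aR)-10a-amino-10-hydroxy-2,3,10,10a-tetrahydro-1H-dipyrrolo[1,2-a:1',2'-d]pyrazin-5-one hydrochloride, both carbinol epimers | O=C1N2CCC[C@]2(N)C(O)n3cccc13.Cl | intermediate
13 | tert-butyl carbamate | NC(=O)OC(C)(C)C | starting material
14 | methyl isothiocyanate | CN=C=S | starting material
15 | tert-butyl N-(methylcarbamothioyl)carbamate (N-Boc-N'-methylthiourea) | CNC(=S)NC(=O)OC(C)(C)C | intermediate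
16 | tert-butyl N-[(methylimino)methylidene]carbamate (N-Boc-N'-methylcarbodiimide) | CN=C=NC(=O)OC(C)(C)C | intermediate (not isolated)
17 | tert-butyl N-[{[(10aR)-10-hydroxy-5-oxo-2,3,10,10a-tetrahydro-1H-dipyrrolo[1,2-a:1',2'-d]pyrazin-10a-yl]amino}(methylamino)methylidene]carbamate, both carbinol epimers | CNC(=NC(=O)OC(C)(C)C)N[C@]12CCCN1C(=O)c1cccn1C2O | intermediate
18 | methanesulfonate of 17 at the carbinol oxygen (C6 mesylate) | CNC(=NC(=O)OC(C)(C)C)N[C@]12CCCN1C(=O)c1cccn1C2OS(C)(=O)=O | intermediate (not isolated)
19 | N-Boc-7-N-methylphakellin, rings B and D cis-fused, 10R; the same spatial arrangement at C6 as the target, where the descriptor reads R only because the bromine-free pyrrole nitrogen ranks below N7 | CN1C(=NC(=O)OC(C)(C)C)N[C@]23CCCN2C(=O)c2cccn2[C@H]13 | intermediate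
20 | N-Boc-7-N-methyldibromophakellin, (6S,10R), bromine at C2 and C3 | CN1C(=NC(=O)OC(C)(C)C)N[C@]23CCCN2C(=O)c2cc(Br)c(Br)n2[C@H]13 | intermediate
21 | (−)-7-N-methyldibromophakellin, (6S,10R) | CN1C(N)=N[C@]23CCCN2C(=O)c2cc(Br)c(Br)n2[C@H]13 | target

## Step count and least certain steps

Total: 11 steps. Longest linear sequence: 10 steps (steps 1–6 and 8–11, from 1); step 7 is a one-step branch that supplies 15.

Step 4 (key step). The most likely failure is weak facial discrimination: the highly stabilised enolate pairs loosely with the cation, the electrophile is an unactivated primary bromide, and alkylation at the solid carbonate surface without the catalyst would give racemic material. Alkylation at N14 ahead of C10, or a 1,3-proton shift of the azaallyl anion toward the N-benzhydryl amidine tautomer, would also erode the result. Fallback: from 7 the annulation is run with an achiral catalyst (Bu4NBr, Cs2CO3, MeCN, rt) to give the racemic tricyclic ketimine dione F1, whose enantiomers are separated by preparative chromatography on a chiral stationary phase; the (R) enantiomer is 10, where the route is rejoined.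

Step 9. Ionisation or substitution at the neopentyl-like C6 may be slow, and ring B may instead open and re-close through pyrrole carbon C4 (isophakellin-type closure), or the guanidine may be sulfonylated. Fallback: from 17, catalytic DBU in MeCN is used to open the pyrrole hemiaminal to its aldehyde form, onto which N7 adds to give the ring D hemiaminal with a free pyrrole N–H F10. Mesylation of F10 under Et3N then generates a cation stabilised by the guanidine nitrogen, and the pyrrole nitrogen closes ring B, so that N1–C6 instead of N7–C6 is the last bond formed; the route is rejoined at 19.

Step 3. Electrophilic bromination of the pyrrole ring, double bromination at C10, or base-induced prototropic isomerisation of 7 to its amidine tautomer may compete. Fallback: from 4, N-chlorination with tBuOCl gives the N14-chloro lactam F2, Et3N eliminates hydrogen chloride to the cyclic N-acylimine F3, and 5 adds to C10 of F3 in the same flask; the route is rejoined at 7.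

Step 8. The hindered, inductively deactivated amine on the aminal carbon may add too slowly to the carbodiimide, which then decays, while the free amine degrades under base. Fallback with reversed roles: from 12, benzyloxycarbonyl isothiocyanate (from benzyl chloroformate and KSCN) acylates N9 to the Cbz-thiourea carbinol F6. EDCI and methylamine convert F6 into the Cbz-protected N-methylguanidine carbinol F7, and closure as in step 9 gives N-Cbz-7-N-methylphakellin F8 (the same compound as A6). Hydrogenolysis over Pd/C before any bromine is present gives 7-N-methylphakellin F9, and NBS (2 equiv) on its trifluoroacetate salt followed by neutralisation gives 21, where the route is rejoined.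

Step 5. Collapse of the tetrahedral alkoxide to the ring-opened aldehyde and a second hydride addition (over-reduction), or alcoholysis of the N-acylpyrrole, may occur. Fallback: from 10, the over-reduction is made deliberate with LiBH4 to give the ring-opened primary alcohol F4; Dess–Martin oxidation gives the aldehyde F5, which should close spontaneously through the pyrrole N–H onto the aldehyde to give 11, where the route is rejoined.

## Further compounds

F1 | step 4 | racemic 10a-[(diphenylmethylidene)amino]-2,3-dihydro-1H-dipyrrolo[1,2-a:1',2'-d]pyrazine-5,10(10aH)-dione | O=C1N2CCCC2(N=C(c3ccccc3)c3ccccc3)C(=O)n3cccc13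
F2 | step 3 | 2-chloro-2,3-dihydropyrrolo[1,2-a]pyrazine-1,4-dione | O=C1N(Cl)CC(=O)n2cccc12
F3 | step 3 | pyrrolo[1,2-a]pyrazine-1,4-dione (cyclic N-acylimine) | O=C1N=CC(=O)n2cccc12
F4 | step 5 | [(2R)-2-[(diphenylmethylidene)amino]-2-(hydroxymethyl)pyrrolidin-1-yl](1H-pyrrol-2-yl)methanone | OC[C@@]1(N=C(c2ccccc2)c2ccccc2)CCCN1C(=O)c1ccc[nH]1
F5 | step 5 | (2R)-2-[(diphenylmethylidene)amino]-1-(1H-pyrrole-2-carbonyl)pyrrolidine-2-carbaldehyde | O=C[C@@]1(N=C(c2ccccc2)c2ccccc2)CCCN1C(=O)c1ccc[nH]1
F6 | step 8 | benzyl N-({[(10aR)-10-hydroxy-5-oxo-2,3,10,10a-tetrahydro-1H-dipyrrolo[1,2-a:1',2'-d]pyrazin-10a-yl]amino}carbonothioyl)carbamate | O=C(OCc1ccccc1)NC(=S)N[C@]12CCCN1C(=O)c1cccn1C2O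
F7 | step 8 | benzyl N-[{[(10aR)-10-hydroxy-5-oxo-2,3,10,10a-tetrahydro-1H-dipyrrolo[1,2-a:1',2'-d]pyrazin-10a-yl]amino}(methylamino)methylidene]carbamate | CNC(=NC(=O)OCc1ccccc1)N[C@]12CCCN1C(=O)c1cccn1C2O
F8 | step 8 | N-Cbz-7-N-methylphakellin | CN1C(=NC(=O)OCc4ccccc4)N[C@]23CCCN2C(=O)c2cccn2[C@H]13
F9 | step 8 | 7-N-methylphakellin | CN1C(N)=N[C@]23CCCN2C(=O)c2cccn2[C@H]13
F10 | step 9 | ring D hemiaminal: tert-butyl carbamate of the spiro 4-hydroxy-3-methyl-2-iminoimidazolidine whose spiro carbon is C2 of a 1-(1H-pyrrole-2-carbonyl)pyrrolidine, (R) at the spiro carbon | CN1C(=NC(=O)OC(C)(C)C)N[C@@]2(CCCN2C(=O)c2ccc[nH]2)C1O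
A1 | alternative 1 | methyl 3,4-dihydro-2H-pyrrole-5-carboxylate | COC(=O)C1=NCCC1
A2 | alternative 1 | 4,5-dibromo-1H-pyrrole-2-carboxylic acid | OC(=O)c1cc(Br)c(Br)[nH]1
A3 | alternative 1 | methyl isocyanide | C[N+]#[C-]
A4 | alternative 1 | methyl (2R)-1-(4,5-dibromo-1H-pyrrole-2-carbonyl)-2-(methylcarbamoyl)pyrrolidine-2-carboxylate | CNC(=O)[C@@]1(C(=O)OC)CCCN1C(=O)c1cc(Br)c(Br)[nH]1
A5 | alternative 2 | 2,3-dihydro-1H-pyrrolizin-1-one carrying a 3-azidopropyl group at C2 and the cis-fused N-methyl, N'-Cbz cyclic guanidine across C2–C3 | CN1C(=NC(=O)OCc2ccccc2)N[C@]2(CCCN=[N+]=[N-])C(=O)c3cccn3[C@H]12
A6 | alternative 2 | N-Cbz-7-N-methylphakellin | CN1C(=NC(=O)OCc4ccccc4)N[C@]23CCCN2C(=O)c2cccn2[C@H]13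
A7 | alternative 3 | rings A, B, C lactam with a C6 methylene, 2,3-dibromopyrrole and the N9 N-Boc-N'-methylguanidine on C10 (R) | CNC(=NC(=O)OC(C)(C)C)N[C@]12CCCN1C(=O)c1cc(Br)c(Br)n1C2
A8 | alternative 3 | N-Boc-7-N-methyldibromophakellin | CN1C(=NC(=O)OC(C)(C)C)N[C@]23CCCN2C(=O)c2cc(Br)c(Br)n2[C@H]13
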